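common to all: enzyme 0.21 µM
- teal: starting material 15 mM; second substrate 30 mM; run made earlier
- violet: starting material 15 mM; second substrate 45 mM; run made earlier
- birch: starting material 15 mM (fed, over 1.5 h); second substrate 30.0 mM; all else is in the flask from the start; the feed brings no volume worth counting; time 2.5 h
- oak: starting material 15 mM; second substrate 30.0 mM; everything together at the start; time 2.5 h
- cedar: starting material 15 mM; second substrate 30.0 mM (fed, over 1.5 h); all else is in the flask from the start; the feed brings no volume worth counting; time 2.5 h

teal run (percent of the starting material charged)

| time / h | target / % | starting material / % |
|---|---|---|
| 0.667 | 10.9 | 88.1 |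
| 1.33 | 22.9 | 76.9 |
| 2.00 | 35.2 | 66.5 |
| 2.50 | 41.8 | 58.4 |

violet run (percent of the starting material charged)

| time / min | target / % | starting material / % |
|---|---|---|
| 2.50 | 0.5 | 100.0 |
| 6.00 | 1.6 | 98.2 |
| 12.0 | 1.4 | 97.3 |
| 30.0 | 7.1 | 92.9 |

(readings scatter by 0.5 percentage points)



1. which flask leads in amount of target, in percent of the starting material charged ("all alike" within 1.5 percentage points) (birch / oak / cedar / all alike)
2. how much target is there at the end, in percent of the starting material charged: birch
3. how much target is there at the end, in percent of the starting material charged: oak
4. how much target is there at the end, in percent of the starting material charged: cedar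

Violet, with 45 mM of second substrate, made target more slowly than teal with 30 mM, so I watched the proportion of second substrate to starting material. The quantity I carried was teal's turnover frequency, the target made per enzyme and per hour over the whole run, 11900 /h. Violet's last reading gave 10100 /h, with that reading's scatter. Oak repeats teal's charge, so the frequency gave me 41.8 % there.

For birch and cedar I reckoned two extreme versions. In the first, the enzyme ignores the proportion, and both flasks stand at oak's figure. In the second, the proportion rules outright. Birch's enzyme makes nothing until the feed ends and then runs at teal's frequency, giving 16.7 %. Cedar's enzyme runs from start to end at the frequency with no second substrate present, which a straight line of inverse frequency against the proportion put at 18500 /h, giving 64.8 %. Neither extreme is the real flask: birch gathers starting material during its feed, and cedar gathers second substrate during its own. As my own estimate I therefore took the middle of each span, 29.2 % for birch and 53.3 % for cedar, with cedar leading.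

The forecast named cedar, with 33 % for birch, 42 % for oak and 48 % for cedar. Its ground for birch, with starting material low against the full second substrate, was that “the reaction runs slowly early on”. Its birch and cedar figures lay inside my spans but differed from my midpoints.

The simulation put cedar in the lead, with 33.5 % for birch, 42.0 % for oak and 50.5 % for cedar, so the forecast held.

    starting material + enzyme ⇌ complex A (K = 5100 /M, k = 2.90 × 10⁷ /M/h)
    complex A → enzyme + target (k = 33000 /h)
    second substrate + enzyme ⇌ complex B (K = 960 /M, k = 2.30 × 10⁷ /M/h)
    complex B → enzyme + second product (k = 16000 /h)
    second substrate ⇌ dormant form (K = 0.190, k = 0.130 /h)

Cedar stood above birch by 17 percentage points partly because second substrate takes enzyme into complex B: with that step taken away, the difference was 8 points, so competition for the enzyme is one part of the gap. Birch ended at 80.1 % of what teal's frequency gives over the same time. Carried to a neighbour of birch with 0.0520 µM of enzyme, the frequency and that share gave 8.30 %, and the neighbour flask gave 8.62 %.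

The readings come from a simulation with made-up constants; the scatter is artificial.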